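The plan rests on tracing the O1–C8a bond of lactone ring B back to a ketone carbon held on C8a (chroman-2-one numbering; ring A carbocycle, ring B lactone). The feature used is that O1 on C8a lies meta to the oxygens on C5 and C7 and is acylated by C2: oxidising an arene next to existing oxygens cannot build that array, whereas a benzaldehyde carries a carbon there from the outset. Peracid ring expansion of a 3-phenylindan-1-one slips O1 between C2 and C8a and so forms ring B in one operation, the C4 stereocentre being already present. The substrate is (3S)-7-bromo-4,6-dimethoxy-3-phenylindan-1-one, whose bromine reserves the future C8.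

Key step: step 4

Assumption: the (S)-BINAP rhodium catalyst is taken to deliver hydride to the alkene face that gives the 3S indanone; should the sense prove opposite, (R)-BINAP is used and nothing else changes.

Step 1
Reactants: 1 2-bromo-3,5-dimethoxybenzaldehyde; 2 (1-phenylvinyl)boronic acid
Product: 3 3,5-dimethoxy-2-(1-phenylvinyl)benzaldehyde
Conditions: Pd(OAc)2 (3 mol%), SPhos (6 mol%), K3PO4, 2 (1.5 equiv), toluene/H2O, 80 °C
Reagents that add atoms: none
Why: Suzuki–Miyaura coupling of an aryl bromide with an alkenylboronic acid; the bulky electron-rich biaryl phosphine is chosen because the bromide is flanked by the formyl and a methoxy group, and the aldehyde is inert under these conditions.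

Step 2
Reactants: 3 3,5-dimethoxy-2-(1-phenylvinyl)benzaldehyde
Product: 4 (3S)-4,6-dimethoxy-3-phenylindan-1-one
Conditions: [Rh(cod)2]BF4 (5 mol%), (S)-BINAP (5.5 mol%), H2 pre-activation then Ar, CH2Cl2, rt
Reagents that add atoms: none
Why: Rhodium-catalysed intramolecular alkene hydroacylation of a 2-(1-substituted vinyl)benzaldehyde: the formyl C–H bond adds to monovalent rhodium, the hydride of the trivalent acyl rhodium hydride is delivered to the phenyl-bearing alkene carbon on the face selected by the C2-symmetric bisphosphine (this sets C3), and reductive elimination joins the acyl carbon to the terminal CH2.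

Step 3
Reactants: 4 (3S)-4,6-dimethoxy-3-phenylindan-1-one
Product: 5 (3S)-7-bromo-4,6-dimethoxy-3-phenylindan-1-one
Conditions: NBS (1.05 equiv), MeCN, 0 °C to rt, dark
Reagents that add atoms: N-bromosuccinimide, O=C1CCC(=O)N1Br
Why: Electrophilic aromatic bromination; C7 is para to the C4 methoxy and ortho to the C6 methoxy group while C5 is wedged between two methoxy groups, the same preference by which 3,5-dimethoxybenzaldehyde brominates next to its formyl group, and without acid or light the ketone α-carbon and the phenyl ring should not compete.

Step 4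
Reactants: 5 (3S)-7-bromo-4,6-dimethoxy-3-phenylindan-1-one
Product: 6 (4S)-8-bromo-5,7-dimethoxy-4-phenylchroman-2-one
Conditions: mCPBA (2.5 equiv), TFA (1.0 equiv), CH2Cl2, 0 °C to rt, dark; aq. Na2SO3, cold aq. NaHCO3 wash
Reagents that add atoms: 3-chloroperbenzoic acid (mCPBA), OOC(=O)c1cccc(Cl)c1
Why: The acid-activated C1 carbonyl takes up the peracid to give the peroxy hemiketal (Criegee adduct), and the aryl carbon C7a shifts from C1 to the proximal peroxide oxygen as 3-chlorobenzoate leaves, which is the Baeyer–Villiger oxidation of a 1-indanone to a 3,4-dihydrocoumarin. Ring B is not closed by a cyclisation but arises by one-atom enlargement of the five-membered ketone ring through this 1,2-shift, O1 ending up bonded to both C8a and C2. No stereocentre is created: the migrating carbon is trigonal, and indanone C3, which becomes C4, is neither enolisable nor touched, so 3S is carried over as 4S. The step needs aryl migration in preference to that of the C2 methylene: a primary alkyl group is a poor migrator, the aryl terminus can bridge in a phenonium-like transition state supported by the ortho ring-fusion carbon, and moving C7a off the carbonyl carbon relieves its peri compression against bromine. It also needs the peracid to spare the dimethoxyarene: the ring is deactivated by the carbonyl group and the bromine, its one free position C5 lies between two methoxy groups, and the reaction is stopped at full conversion so that the more electron-rich lactone is not hydroxylated.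

Step 5
Reactants: 6 (4S)-8-bromo-5,7-dimethoxy-4-phenylchroman-2-one; 7 (R)-2-methylbutanoic acid
Product: 9 (4S)-8-bromo-5,7-dimethoxy-6-[(2R)-2-methylbutanoyl]-4-phenylchroman-2-one, via (R)-2-methylbutanoyl chloride 8 (not isolated)
Conditions: 7 (1.3 equiv), (COCl)2 (0.95 equiv to 7), cat. DMF, CH2Cl2, 0 °C to rt; then 6, TiCl4 (2.5 equiv), CH2Cl2, −20 to 0 °C
Reagents that add atoms: none
Why: Friedel–Crafts acylation: with C8 occupied by bromine, C6 (ortho to both methoxy groups, para to O1) is the only ring carbon left, and making the acid chloride cold and using TiCl4 below 0 °C keeps ketene formation and enolisation, the two ways C2' could be lost, to a minimum.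

Step 6
Reactants: 9 (4S)-8-bromo-5,7-dimethoxy-6-[(2R)-2-methylbutanoyl]-4-phenylchroman-2-one
Product: 10 (4S)-8-bromo-5,7-dihydroxy-6-[(2R)-2-methylbutanoyl]-4-phenylchroman-2-one
Conditions: BBr3 (5 equiv), CH2Cl2, −78 to 0 °C; then ice water
Reagents that add atoms: none
Why: Lewis-acid cleavage of aryl methyl ethers; both methoxy groups are ortho to the ketone and should leave through boron chelates at low temperature, while the aryl bromide, the lactone (no nucleophile is present before the cold quench) and both stereocentres are left alone.

Step 7
Reactants: 10 (4S)-8-bromo-5,7-dihydroxy-6-[(2R)-2-methylbutanoyl]-4-phenylchroman-2-one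
Product: 11 (4S)-5,7-dihydroxy-6-[(2R)-2-methylbutanoyl]-4-phenylchroman-2-one
Conditions: H2 (1 atm), 10% Pd/C, NaOAc, EtOAc, rt
Reagents that add atoms: none
Why: Catalytic hydrogenolysis of the aryl C–Br bond, placed before any alkene is present; the hydrogen-bonded aryl ketone is slow to reduce, and a non-nucleophilic solvent with acetate as acid scavenger keeps the lactone closed.

Step 8
Reactants: 11 (4S)-5,7-dihydroxy-6-[(2R)-2-methylbutanoyl]-4-phenylchroman-2-one; 12 prenyl bromide (1-bromo-3-methylbut-2-ene, two equivalents incorporated)
Product: 13 (4S)-5-hydroxy-6-[(2R)-2-methylbutanoyl]-8,8-bis(3-methylbut-2-en-1-yl)-4-phenyl-3,4-dihydro-2H-chromene-2,7(8H)-dione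
Conditions: NaH (3.0 equiv), 12 (2.3 equiv), toluene/THF, 0 °C to rt; then cold 0.5 M HCl
Reagents that add atoms: none
Why: Alkylative dearomatisation of an acylphloroglucinol: C8 is the only ring carbon still bearing hydrogen, the sodium phenoxide in a non-polar medium is alkylated at carbon and not at oxygen, the first prenyl group gives the 8-prenyl phenol and the second makes C8 quaternary with the C7 ketone and the C5 enol hydrogen-bonded to the acyl group; C8 carries two identical groups, so no stereocentre arises, and a hydride base without a nucleophilic counter-ion spares the lactone.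

Compound list
1 | 2-bromo-3,5-dimethoxybenzaldehyde | O=Cc1c(Br)c(OC)cc(OC)c1 | starting material
2 | (1-phenylvinyl)boronic acid | OB(O)C(=C)c1ccccc1 | starting material
3 | 3,5-dimethoxy-2-(1-phenylvinyl)benzaldehyde | O=Cc1cc(OC)cc(OC)c1C(=C)c1ccccc1 | intermediate
4 | (3S)-4,6-dimethoxy-3-phenylindan-1-one | O=C1C[C@@H](c2ccccc2)c2c(OC)cc(OC)cc12 | intermediate
5 | (3S)-7-bromo-4,6-dimethoxy-3-phenylindan-1-one | O=C1C[C@@H](c2ccccc2)c2c(OC)cc(OC)c(Br)c12 | intermediate
6 | (4S)-8-bromo-5,7-dimethoxy-4-phenylchroman-2-one | O=C1C[C@@H](c2ccccc2)c2c(OC)cc(OC)c(Br)c2O1 | intermediate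
7 | (R)-2-methylbutanoic acid | CC[C@@H](C)C(=O)O | starting material
8 | (R)-2-methylbutanoyl chloride | CC[C@@H](C)C(=O)Cl | intermediate
9 | (4S)-8-bromo-5,7-dimethoxy-6-[(2R)-2-methylbutanoyl]-4-phenylchroman-2-one | O=C1C[C@@H](c2ccccc2)c2c(OC)c(C(=O)[C@H](C)CC)c(OC)c(Br)c2O1 | intermediate
10 | (4S)-8-bromo-5,7-dihydroxy-6-[(2R)-2-methylbutanoyl]-4-phenylchroman-2-one | O=C1C[C@@H](c2ccccc2)c2c(O)c(C(=O)[C@H](C)CC)c(O)c(Br)c2O1 | intermediate
11 | (4S)-5,7-dihydroxy-6-[(2R)-2-methylbutanoyl]-4-phenylchroman-2-one | O=C1C[C@@H](c2ccccc2)c2c(O)c(C(=O)[C@H](C)CC)c(O)cc2O1 | intermediate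
12 | prenyl bromide (1-bromo-3-methylbut-2-ene) | CC(C)=CCBr | starting material
13 | (4S)-5-hydroxy-6-[(2R)-2-methylbutanoyl]-8,8-bis(3-methylbut-2-en-1-yl)-4-phenyl-3,4-dihydro-2H-chromene-2,7(8H)-dione | CC[C@@H](C)C(=O)C1=C(O)C2=C(OC(=O)C[C@H]2c2ccccc2)C(CC=C(C)C)(CC=C(C)C)C1=O | target

Total step count: 8. Longest linear sequence: 8 steps (1 to 13); acid 7 enters at step 5 and is activated in the flask.

Steps most likely to fail

Step 4. The C2 methylene may migrate in place of the aryl carbon, because the aryl group is made electron-poor and crowded by its ortho bromine, or the peracid may attack the ring. The fallback sets out from 4 and moves the oxidation ahead of the halogenation. Buffered mCPBA in CH2Cl2 applied to 4 should give (4S)-5,7-dimethoxy-4-phenylchroman-2-one F1, the migrating aryl group now being unhindered and free of the halogen. NBS in MeCN should then brominate C8, which is para to the C5 methoxy group, whereas C6 lies between two methoxy groups. The route is rejoined at 6.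

Step 8. Alkylation may occur at oxygen, may stall after the first prenyl group, or the base may open the lactone. The fallback sets out from 11 and builds the quaternary carbon without added base. Pd(PPh3)4 with allyl tert-butyl carbonate in THF at rt (Tsuji–Trost allylation, in which any O-allyl ether re-ionises and funnels to carbon) should give (4S)-5-hydroxy-6-[(2R)-2-methylbutanoyl]-4-phenyl-8,8-di(prop-2-en-1-yl)-3,4-dihydro-2H-chromene-2,7(8H)-dione F2. Cross-metathesis of both allyl groups with 2-methyl-2-butene (second-generation Grubbs catalyst, CH2Cl2, 40 °C) then arrives at 13.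

Step 5. Substitution at the doubly flanked C6 may be slow, and forcing it may erode the configuration at C2' through ketene formation or enolisation. The fallback sets out from 6 and frees the phenols first. BBr3 in CH2Cl2 should give (4S)-8-bromo-5,7-dihydroxy-4-phenylchroman-2-one F3, whose ring is far more nucleophilic and whose C6 is less encumbered. C-acylation with acid chloride 8 and AlCl3 in CH2Cl2/PhNO2 at 0 °C then gives 10 directly, where the route is rejoined.

Further compounds
F1 | step 4 | (4S)-5,7-dimethoxy-4-phenylchroman-2-one | O=C1C[C@@H](c2ccccc2)c2c(OC)cc(OC)cc2O1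
F2 | step 8 | (4S)-5-hydroxy-6-[(2R)-2-methylbutanoyl]-4-phenyl-8,8-di(prop-2-en-1-yl)-3,4-dihydro-2H-chromene-2,7(8H)-dione | CC[C@@H](C)C(=O)C1=C(O)C2=C(OC(=O)C[C@H]2c2ccccc2)C(CC=C)(CC=C)C1=O
F3 | step 5 | (4S)-8-bromo-5,7-dihydroxy-4-phenylchroman-2-one | O=C1C[C@@H](c2ccccc2)c2c(O)cc(O)c(Br)c2O1
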